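**Retrosynthetic overview**
1. Target 24 ⇐ C1 ketone 23 (Luche reduction sets 1β-OH last).
2. 23 ⇐ aldehyde–allylboronate 21: ring B is closed last at C7–C8 by intramolecular allylboration, in which C7 (the β-carbon of an acrylate) is the nucleophile; this sets C7 and C8. The aldehyde comes from an allyl group.
3. C6–C7 ⇐ ring-A aldehyde 11 + metalated methyl propiolate (the same C7 carbon, used as a nucleophile a first time; chelation sets C6), then angelate ester and syn-hydrocupration/borylmethylation.
4. 11 ⇐ enone 5 + 2-lithio-1,3-dithiane (formyl anion, C5–C6) + allyl bromide (C9–C10): one-pot conjugate addition/alkylation relays C4 to C5 and C10.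
5. 5 ⇐ (R)-linalool (supplies C4) by singlet-oxygen ene/dehydration and RCM. Ring A is formed first (RCM), ring B last (allylboration).

Assumption: eudesmane numbering (C1–C15) and α/β (β = face of the C10 methyl) are used for all intermediates; carbon building blocks that end up in the skeleton are numbered as reactants, and only other atom donors appear under "Reagents that add atoms".

**Step 1**
Reactants: 1 (R)-(−)-linalool
Product: 3 (6R)-6-hydroxy-2,6-dimethylocta-1,7-dien-3-one, via allylic hydroperoxide 2 (not isolated)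
Conditions: O2, TPP (cat.), hν, CH2Cl2, 0 °C; then Ac2O, pyridine, DMAP (cat.), 0 °C → rt
Reagents that add atoms: oxygen O=O
Why: Schenck ene reaction of singlet oxygen at the trisubstituted alkene gives the secondary allylic hydroperoxide (about 1:1 with its tertiary regioisomer, which is separated), and Kornblum–DeLaMare-type dehydration turns it into the isopropenyl ketone, leaving the vinyl carbinol and its (R) centre (later C4) untouched.

**Step 2**
Reactants: 3 (6R)-6-hydroxy-2,6-dimethylocta-1,7-dien-3-one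
Product: 5 (4R)-2,4-dimethyl-4-(trimethylsilyloxy)cyclohex-2-en-1-one, via hydroxy enone 4 (not isolated)
Conditions: Hoveyda–Grubbs II (3 mol %), toluene (0.02 M), 80 °C; then N-(trimethylsilyl)imidazole, rt
Reagents that add atoms: N-(trimethylsilyl)imidazole C[Si](C)(C)n1ccnc1
Why: Ring-closing metathesis between the vinyl carbinol and the 1,1-disubstituted enone alkene closes ring A with loss of ethylene, and in-pot silylation masks the tertiary alcohol as a non-directing TMS ether; no new stereocentre.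

**Step 3**
Reactants: 5 (4R)-2,4-dimethyl-4-(trimethylsilyloxy)cyclohex-2-en-1-one; 6 1,3-dithiane; 7 allyl bromide
Product: 10 (2R,3R,4R)-2-allyl-3-(1,3-dithian-2-yl)-2,4-dimethyl-4-(trimethylsilyloxy)cyclohexan-1-one, via 2-lithio-1,3-dithiane 8 (not isolated), via lithium enolate 9 (not isolated)
Conditions: 6, n-BuLi, THF, −30 °C; HMPA, 5, −78 °C; then 7, −78 → −20 °C
Reagents that add atoms: none
Why: Corey–Seebach acyl-anion conjugate addition: HMPA-solvated 2-lithio-1,3-dithiane adds 1,4 to the enone anti to the pseudo-axial C4–OSiMe3 (sets C5), and the tetrasubstituted enolate is allylated anti to the new dithianyl group (sets quaternary C10, methyl cis to the dithianyl group).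

**Step 4**
Reactants: 10 (2R,3R,4R)-2-allyl-3-(1,3-dithian-2-yl)-2,4-dimethyl-4-(trimethylsilyloxy)cyclohexan-1-one
Product: 11 (1R,2R,6R)-2-allyl-6-hydroxy-2,6-dimethyl-3-oxocyclohexane-1-carbaldehyde
Conditions: PhI(OCOCF3)2, MeCN/H2O 9:1, 0 °C → rt
Reagents that add atoms: water O
Why: Oxidative dithioacetal hydrolysis with a hypervalent iodine reagent frees the C6 aldehyde without touching the allyl group, and the trifluoroacetic acid released cleaves the tertiary TMS ether so that the C4 hydroxyl can direct the next step.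

**Step 5**
Reactants: 11 (1R,2R,6R)-2-allyl-6-hydroxy-2,6-dimethyl-3-oxocyclohexane-1-carbaldehyde; 12 methyl propiolate
Product: 14 methyl (4R)-4-hydroxy-4-(2-allyl-6-hydroxy-2,6-dimethyl-3-oxocyclohexyl)but-2-ynoate (6α-OH; ring centres as in 11), via lithium methyl propiolate 13 (not isolated)
Conditions: 12, LiHMDS, THF, −78 °C; MgBr2·OEt2; then 11, −78 °C; NH4Cl (aq)
Reagents that add atoms: none
Why: Metalated propiolate (a β-acrylate anion equivalent) adds 1,2 to the aldehyde faster than to the neopentyl C1 ketone; the Mg(II) chelate between the C4 alkoxide and the aldehyde oxygen holds the formyl group equatorial, the two axial methyls block the β face, and α-face attack (Cram-chelate control) gives the 6α-carbinol.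

**Step 6**
Reactants: 14 methyl (4R)-4-hydroxy-4-(2-allyl-6-hydroxy-2,6-dimethyl-3-oxocyclohexyl)but-2-ynoate; 15 angelic anhydride
Product: 17 6-O-angeloyl 4-O-trimethylsilyl derivative of 14, via angelate alcohol 16 (not isolated)
Conditions: 15, DMAP (0.2 equiv), i-Pr2NEt, CH2Cl2, 0 °C → rt; then BSA, 40 °C
Reagents that add atoms: N,O-bis(trimethylsilyl)acetamide CC(=N[Si](C)(C)C)O[Si](C)(C)C
Why: DMAP-catalysed acylation with angelic anhydride esterifies only the secondary propargylic alcohol (the tertiary C4–OH is inert; low temperature avoids Z to E isomerisation), and BSA then silylates the tertiary alcohol so that no acidic proton remains for the organocopper step.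

**Step 7**
Reactants: 17 6-O-angeloyl 4-O-trimethylsilyl ynoate; 18 2-(iodomethyl)-4,4,5,5-tetramethyl-1,3,2-dioxaborolane
Product: 20 2-(methoxycarbonyl)allylboronate with C6 cis to CO2Me and trans to CH2Bpin, via α-cuprio enoate 19 (not isolated)
Conditions: [(Ph3P)CuH]6 (0.22 equiv), THF, −78 → −40 °C; then HMPA, 18, −40 → 0 °C
Reagents that add atoms: none
Why: Proposed new method: syn-hydrocupration of the ynoate by Stryker's reagent puts H on C7 and Cu on C11 on the same side, and the α-cuprio enoate is trapped with retention by ICH2Bpin (boron ate complex, then 1,2-metallate shift), giving the allylboronate with C6 trans to CH2Bpin; the closest known reaction types are carbocupration or hydroalumination of alkynoates with halomethylboronate trapping and Stryker reduction of ynoates to Z-enoates.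

**Step 8**
Reactants: 20 2-(methoxycarbonyl)allylboronate
Product: 23 methyl 6α-angeloyloxy-4α,8α-dihydroxy-1-oxoeudesm-11(13)-en-12-oate, via C8 aldehyde 21 (not isolated), via O8 pinacol borate 22 (not isolated)
Conditions: OsO4 (2 mol %), NaIO4, 2,6-lutidine, dioxane/H2O 3:1, rt → 40 °C; then 0.5 M citric acid, rt
Reagents that add atoms: osmium tetroxide O=[Os](=O)(=O)=O; sodium periodate [Na+].[O-]I(=O)(=O)=O
Why: Lemieux–Johnson cleavage of the only electron-rich terminal alkene unmasks the C8 aldehyde, which is captured by intramolecular allylboration through a chair Zimmerman–Traxler transition state fused trans to the forming ring-B chair; the fixed alkene geometry and the trans ring fusion put C11 and O8 equatorial, which sets 7β-C and 8α-OH and moves the alkene to C11=C13, and mild acid then hydrolyses the borate and the TMS ether.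

**Step 9**
Reactants: 23 methyl 6α-angeloyloxy-4α,8α-dihydroxy-1-oxoeudesm-11(13)-en-12-oate
Product: 24 methyl 6α-angeloyloxy-1β,4α,8α-trihydroxyeudesm-11(13)-en-12-oate (CNP0136844.1)
Conditions: NaBH4, CeCl3·7H2O, MeOH, −40 °C
Reagents that add atoms: none
Why: Luche reduction: hydride attacks the C1 ketone of the rigid trans-decalin axially from the α face (the β face is shielded by the axial C10 methyl), giving the equatorial 1β-alcohol, while CeCl3 suppresses 1,4-reduction of the acrylate.

**Compound list**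
1 | (R)-(−)-linalool | CC(C)=CCC[C@@](C=C)(C)O | starting material
2 | (6R)-3-hydroperoxy-2,6-dimethylocta-1,7-dien-6-ol (C3 epimers) | C=C(C)C(OO)CC[C@@](C=C)(C)O | intermediate
3 | (6R)-6-hydroxy-2,6-dimethylocta-1,7-dien-3-one | C=C(C)C(=O)CC[C@@](C=C)(C)O | intermediate
4 | (4R)-4-hydroxy-2,4-dimethylcyclohex-2-en-1-one | O=C1CC[C@@](C)(O)C=C1C | intermediate
5 | (4R)-2,4-dimethyl-4-(trimethylsilyloxy)cyclohex-2-en-1-one | O=C1CC[C@@](C)(O[Si](C)(C)C)C=C1C | intermediate
6 | 1,3-dithiane | C1CSCSC1 | starting material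
7 | allyl bromide | C=CCBr | starting material
8 | 2-lithio-1,3-dithiane | [Li]C1SCCCS1 | intermediate
9 | lithium enolate of the 1,4-adduct (C1–OLi, C1=C10) | C1(SCCCS1)[C@@H]2C(C)=C(O[Li])CC[C@@]2(C)O[Si](C)(C)C | intermediate
10 | (2R,3R,4R)-2-allyl-3-(1,3-dithian-2-yl)-2,4-dimethyl-4-(trimethylsilyloxy)cyclohexan-1-one (4α-OTMS, 5β-dithianyl, 10β-Me, 10α-allyl) | C1(SCCCS1)[C@@H]2[C@@](C)(CC=C)C(=O)CC[C@@]2(C)O[Si](C)(C)C | intermediate
11 | (1R,2R,6R)-2-allyl-6-hydroxy-2,6-dimethyl-3-oxocyclohexane-1-carbaldehyde | O=C[C@@H]1[C@@](C)(CC=C)C(=O)CC[C@@]1(C)O | intermediate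
12 | methyl propiolate | C#CC(=O)OC | starting material
13 | lithium methyl propiolate | [Li]C#CC(=O)OC | intermediate
14 | methyl (4R)-4-hydroxy-4-(2-allyl-6-hydroxy-2,6-dimethyl-3-oxocyclohexyl)but-2-ynoate (6α-OH, 4α-OH) | COC(=O)C#C[C@H](O)[C@@H]1[C@@](C)(CC=C)C(=O)CC[C@@]1(C)O | intermediate
15 | angelic anhydride [(Z)-2-methylbut-2-enoic anhydride] | C/C=C(/C)C(=O)OC(=O)/C(C)=C\C | starting material
16 | 6-O-angelate of 14 (free 4α-OH) | COC(=O)C#C[C@H](OC(=O)/C(C)=C\C)[C@@H]1[C@@](C)(CC=C)C(=O)CC[C@@]1(C)O | intermediate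
17 | 6-O-angelate 4-O-TMS ether of 14 | COC(=O)C#C[C@H](OC(=O)/C(C)=C\C)[C@@H]1[C@@](C)(CC=C)C(=O)CC[C@@]1(C)O[Si](C)(C)C | intermediate
18 | 2-(iodomethyl)-4,4,5,5-tetramethyl-1,3,2-dioxaborolane (ICH2Bpin) | ICB1OC(C)(C)C(C)(C)O1 | starting material
19 | α-cuprio enoate (Cu on C11 cis to H7; phosphine ligand omitted) | COC(=O)/C([Cu])=C\[C@H](OC(=O)/C(C)=C\C)[C@@H]1[C@@](C)(CC=C)C(=O)CC[C@@]1(C)O[Si](C)(C)C | intermediate
20 | methyl 2-[(pinacolatoboryl)methyl]alk-2-enoate, C6(OAng) cis to CO2Me (Z by CIP), 10α-allyl, 4α-OTMS, C1 ketone | COC(=O)/C(CB1OC(C)(C)C(C)(C)O1)=C\[C@H](OC(=O)/C(C)=C\C)[C@@H]2[C@@](C)(CC=C)C(=O)CC[C@@]2(C)O[Si](C)(C)C | intermediate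
21 | C8 aldehyde of 20 (10α-CH2CHO) | COC(=O)/C(CB1OC(C)(C)C(C)(C)O1)=C\[C@H](OC(=O)/C(C)=C\C)[C@@H]2[C@@](C)(CC=O)C(=O)CC[C@@]2(C)O[Si](C)(C)C | intermediate
22 | cyclised 8α-O-Bpin borate, 4α-OTMS, 1-oxo | C=C(C(=O)OC)[C@H]1[C@H](OC(=O)/C(C)=C\C)[C@@H]2[C@@](C)(C[C@@H]1OB3OC(C)(C)C(C)(C)O3)C(=O)CC[C@@]2(C)O[Si](C)(C)C | intermediate
23 | methyl 6α-angeloyloxy-4α,8α-dihydroxy-1-oxoeudesm-11(13)-en-12-oate (5α-H, 7α-H, 10β-Me) | C=C(C(=O)OC)[C@H]1[C@H](OC(=O)/C(C)=C\C)[C@@H]2[C@@](C)(C[C@@H]1O)C(=O)CC[C@@]2(C)O | intermediate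
24 | methyl 6α-angeloyloxy-1β,4α,8α-trihydroxyeudesm-11(13)-en-12-oate (CNP0136844.1) | C=C(C(=O)OC)[C@H]1[C@H](OC(=O)/C(C)=C\C)[C@@H]2[C@@](C)(C[C@@H]1O)[C@H](O)CC[C@@]2(C)O | target

**Total step count:** 9. **Longest linear sequence:** 9 steps (from (R)-linalool).

**Three steps most likely to fail**

Step 3 (1,4-addition of the dithiane anion to an α-methyl enone next to a quaternary carbon; 1,2-addition or poor facial control are possible). The fallback sets out from 5 and comes back at 11, and replaces the anion by a radical formyl equivalent. Photocatalytic Giese addition of the 1,3-dioxolan-2-yl radical (1,3-dioxolane, decatungstate, 390 nm) to 5 gives dioxolanyl ketone F1. TMSCl/NaI/Et3N gives the thermodynamic tetrasubstituted silyl enol ether F2. MeLi then allyl bromide gives the allylated dioxolanyl ketone F3. Aqueous TFA/THF removes the acetal and the TMS ether to give 11.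

Step 5 (chelation may not control C6, and the acetylide may compete for the C1 ketone). The fallback sets out from 11 and comes back at 14, and sets C6 by reagent-controlled reduction instead of addition. Lithium methyl propiolate is added without the magnesium salt, which gives 14 mixed with its C6 epimer F4. Dess–Martin oxidation of the mixture gives ynone F5. Reduction with (R)-Me-CBS/catecholborane at −78 °C (alkyne as the small group) gives 14.

Step 7 (untested trapping of the copper intermediate; possible E/Z leakage or reductive aldol onto the C1 ketone). The fallback sets out from 17 and comes back at 20, and builds the same allylboronate by cross-coupling. Pd(PPh3)4-catalysed syn-hydrostannation with Bu3SnH gives α-stannyl enoate F6. Iodine gives α-iodo enoate F7 with retention. Negishi coupling with pinBCH2ZnI (from 18 and zinc dust) gives 20.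

**Further compounds**
F1 | step 3 | (3R,4R)-3-(1,3-dioxolan-2-yl)-2,4-dimethyl-4-(trimethylsilyloxy)cyclohexan-1-one (C2 epimers) | O1CCOC1[C@@H]2C(C)C(=O)CC[C@@]2(C)O[Si](C)(C)C
F2 | step 3 | tetrasubstituted trimethylsilyl enol ether of F1 | O1CCOC1[C@@H]2C(C)=C(O[Si](C)(C)C)CC[C@@]2(C)O[Si](C)(C)C
F3 | step 3 | 2-allyl-3-(1,3-dioxolan-2-yl)-2,4-dimethyl-4-(trimethylsilyloxy)cyclohexan-1-one (configuration as in 10) | O1CCOC1[C@@H]2[C@@](C)(CC=C)C(=O)CC[C@@]2(C)O[Si](C)(C)C
F4 | step 5 | C6 epimer of 14 (6β-OH) | COC(=O)C#C[C@@H](O)[C@@H]1[C@@](C)(CC=C)C(=O)CC[C@@]1(C)O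
F5 | step 5 | C6 ynone: methyl 4-oxo-4-(2-allyl-6-hydroxy-2,6-dimethyl-3-oxocyclohexyl)but-2-ynoate | COC(=O)C#CC(=O)[C@@H]1[C@@](C)(CC=C)C(=O)CC[C@@]1(C)O
F6 | step 7 | α-(tributylstannyl) enoate, Sn cis to H7 | COC(=O)/C([Sn](CCCC)(CCCC)CCCC)=C\[C@H](OC(=O)/C(C)=C\C)[C@@H]1[C@@](C)(CC=C)C(=O)CC[C@@]1(C)O[Si](C)(C)C
F7 | step 7 | α-iodo enoate, I cis to H7 | COC(=O)/C(I)=C\[C@H](OC(=O)/C(C)=C\C)[C@@H]1[C@@](C)(CC=C)C(=O)CC[C@@]1(C)O[Si](C)(C)C
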